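Between 20.0 min and 25.0 min the dawn run gained 2.5 percentage points of E, against 5.1 points between 10.0 min and 15.0 min, and my colleague and I read that drop differently.

- dawn: Z 0.26 M; J 0.52 M; the very flask that is asked about, followed so far
- flask: Z 0.26 M; J 0.520 M; time 80 min; volume of the second phase over the first 1.0

dawn run (percent of the Z charged): time / min: E / % = 5.00: 3.9; 10.0: 8.8; 15.0: 13.9; 20.0: 18.6; 25.0: 21.1

(each reading ± 0.5 percentage points)

- in the second phase: J; everything else is in the first
- charges count per volume of the first phase; a concentration in a rate is the amount of a species over the volume of its own phase; every rate counts per litre of the first phase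
- what was read earlier has a scatter of 0.5 percentage points, one standard deviation
- the earlier runs hold the two phases in the same ratio of volumes as the flask asked about

- how much E there is at 80 min, in percent of the Z charged
- the change that raises the amount of E at 80 min, in percent of the Z charged most ("none" if none brings more than 2 percentage points) (gamma / eta / none)
- amount of E at 80 min, in percent of the Z charged, after gamma

I read the drop as the approach to a final level, though each gain carries the scatter of two readings. In these readings the gain fell to half over 10.0 min. From this I reckon a decade time, the time in which the gap to a final level shrinks tenfold: 32.3 min, a relaxation time counted in powers of ten. Summing the shrinking gains puts the level near 26.9%. Since 80 min is 2.48 decade times, the gap by then should have shrunk about 300-fold. So I say y is about 26.9%. Faster transfer should hurry the approach and leave the level, so I expect gamma to bring under 2 points. I bet on none, though the dawn run, at the single c_J of 0.52 M, shows nothing of what a higher c_J does to the level.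

My colleague runs a rate law forward instead and forecasts 50% (36% to 62%), best eta, and 62% after gamma (44% to 82%): “Doubling J helps in either regime”.

The flask gives 22.3%, best none, and 21.9% after gamma; gamma changes E by −0.39 points and eta by −3.6 points. My figure for y stands 4.6 points above the flask's. My colleague's straight line fits the dawn readings up to 18.6% at 20.0 min.

    L ⇌ J, rate k1*([L] - [J]/K1) per volume of the first phase (partition coefficient = 0.550, kL = 0.0550 min⁻¹)
    Z + L ⇌ E (K = 2.40 M⁻¹, k = 0.0680 M⁻¹ min⁻¹)
    L + E → G (k = 0.0590 M⁻¹ min⁻¹)
    L → D (k = 2.80 × 10⁻⁵ min⁻¹)

The same flask left until 3.0 h tests the decade time. From 80 min to then lie 3.10 decade times, but E went from 22.3% to 14.2%, a move of 0.196 of a power of ten. So E is falling there, not resting at a level, and reckoned over that stretch its fall has a decade time of its own, 508 min, longer than the one read from the dawn climb. G stood at 22.9% at 80.0 min and at 42.9% in that later flask.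

The earlier runs and the new flask stem from a simulated flask from invented constants, and the scatter is random.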